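**Plan**

- Lactone atoms are counted O1, C2 (carbonyl), C3 (=CH2), C4 (CO2H), C5 (side chain); systematic names count the ring from the other side.
- Retrosynthesis: (a) the exocyclic C3=CH2 carbon is removed (carboxylation/Mannich methylenation, the remote ketone being masked as a ketal only for that stage); (b) the ring bond O1–C5 is cut back to a C5–H bond; (c) C4–C5 is traced to the C=C of an alkylidenesuccinic half-ester, cut by Wittig olefination into 15-oxohexadecanal and a C4 ylide; (d) the aldehyde is cut into cyclopentadecanolide and one methyl carbon.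
- Enabling feature: in the five-membered lactone ring O1 is bonded to C5, and C5 lies γ to the C2 carboxyl along C2–C3–C4–C5. Opened at O1–C5, the molecule is an (R)-2-alkylsuccinic acid whose C4 carboxyl is a methyl ester, whose free acid is the future C2, and in which C5 is the only γ-CH2 that acid can reach.
- Forward: the chain is assembled linearly (steps 1–5), the alkene is hydrogenated (step 6), the only ring is closed by carboxylate-directed γ-C–H lactonization (step 7), and hydrolysis, ketalization, C3 methylenation and deketalization finish the target (steps 8–11).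
- Stereochemistry: C4 comes from the rhodium/(S,S)-Et-DuPHOS hydrogenation; C5 comes from the C–H lactonization, where the chiral manganese catalyst selects one of the two C5 hydrogens and the C4 ester reinforces the trans outcome.

Key step: step 7

Assumption: the (S,S) antipodes of Et-DuPHOS and of the manganese catalyst are taken to be the ones that lead to (3R)-10 and to (2R,3S)-11; if either sense proves opposite, the mirror-image ligand is used with no other change.

Abbreviations: Et-DuPHOS = 1,2-bis(2,5-diethylphospholan-1-yl)benzene; TIPSpdp = N,N'-bis[(5-triisopropylsilylpyridin-2-yl)methyl]-2,2'-bipyrrolidine.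

**Route**

Step 1
Reactants: 1 cyclopentadecanolide
Product: 2 15-hydroxy-N-methoxy-N-methylpentadecanamide
Conditions: MeNH(OMe)·HCl (2 equiv), iPrMgCl (4 equiv), THF, −20 → 0 °C; aq. NH4Cl
Reagents that add atoms: N,O-dimethylhydroxylamine hydrochloride, CNOC.Cl
Why: Aminolysis of the lactone by the chloromagnesium amide formed from the hydroxylamine salt and iPrMgCl (Weinreb amide formation from an ester); the released ω-alkoxide cannot re-close a sixteen-membered ring under these conditions.

Step 2
Reactants: 2 15-hydroxy-N-methoxy-N-methylpentadecanamide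
Product: 3 16-hydroxyhexadecan-2-one
Conditions: MeMgBr (3 equiv), THF, 0 °C → rt; aq. NH4Cl
Reagents that add atoms: methylmagnesium bromide, C[Mg]Br
Why: Weinreb ketone synthesis: after the first equivalent has deprotonated the hydroxyl, MeMgBr adds once to the amide and the magnesium-chelated tetrahedral intermediate holds until work-up, so no tertiary alcohol should form.

Step 3
Reactants: 3 16-hydroxyhexadecan-2-one
Product: 4 15-oxohexadecanal
Conditions: TEMPO (10 mol%), PhI(OAc)2 (1.1 equiv), CH2Cl2, rt
Reagents that add atoms: none
Why: Oxoammonium-mediated alcohol oxidation (TEMPO/PhI(OAc)2) takes the primary alcohol to the aldehyde without over-oxidation in the absence of water and leaves the ketone untouched.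

Step 4
Reactants: 5 triphenylphosphine; 6 maleic anhydride
Product: 8 3-(methoxycarbonyl)-3-(triphenyl-λ5-phosphanylidene)propanoic acid, via ylide anhydride 7 (not isolated)
Conditions: acetone, rt; then MeOH, rt
Reagents that add atoms: methanol, CO
Why: Conjugate addition of the phosphine to maleic anhydride and proton shift give the ylide anhydride, and ring-opening methanolysis should deliver the ester-stabilised Wittig reagent carrying the free CH2CO2H arm, the phosphorus counterpart of a Stobbe half-ester.

Step 5
Reactants: 4 15-oxohexadecanal; 8 3-(methoxycarbonyl)-3-(triphenyl-λ5-phosphanylidene)propanoic acid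
Product: 9 (3E)-3-(methoxycarbonyl)-18-oxononadec-3-enoic acid
Conditions: toluene, 60 °C; extraction into aq. NaHCO3, then acidification
Reagents that add atoms: none
Why: Wittig olefination with an ester-stabilised ylide is selective for the aldehyde over the methyl ketone and E-selective, and it gives the alkylidenesuccinic half-ester with the free acid on the CH2 arm without any base that could enolize the ketone, so no ketal is needed before the C–H oxidation.

Step 6
Reactants: 9 (3E)-3-(methoxycarbonyl)-18-oxononadec-3-enoic acid
Product: 10 (3R)-3-(methoxycarbonyl)-18-oxononadecanoic acid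
Conditions: [Rh(cod)2]BF4 (1 mol%), (S,S)-Et-DuPHOS (1.1 mol%), NaOMe (0.1 equiv), H2 (5 bar), MeOH, rt
Reagents that add atoms: none
Why: Rhodium-catalysed asymmetric hydrogenation of an itaconate-type half-ester: the carboxylate arm and the alkene chelate the monovalent rhodium centre and the (S,S) ligand should direct hydrogen to the face that makes C3 of 10 (the future C4) R, while an isolated ketone is not reduced by a cationic rhodium bisphosphine at this pressure.

Step 7
Reactants: 10 (3R)-3-(methoxycarbonyl)-18-oxononadecanoic acid
Product: 11 methyl (2R,3S)-5-oxo-2-(14-oxopentadecyl)oxolane-3-carboxylate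
Conditions: [Mn(OTf)2((S,S)-TIPSpdp)] (2 mol%), aq. H2O2 (1.5 equiv, slow addition), CF3CH2OH, 0 °C
Reagents that add atoms: none
Why: Proposed new method: the carboxylate of 10 binds the divalent manganese complex, H2O2 converts it into a pentavalent manganese oxo carboxylate, this removes one hydrogen from C5 by 1,7-hydrogen atom transfer, and the short-lived secondary radical is captured by the bound carboxylate oxygen, so that two hydrogens are lost overall and H2O2 ends as water. The closest known reaction type is the carboxylate-directed, manganese-catalysed enantioselective γ-C–H lactonization of aliphatic acids with H2O2 in fluorinated alcohols; new here are the succinic half-ester substrate, whose γ-C–H bonds lie β to an ester carbonyl, and the stereocentre between the directing acid and the reacting carbon. The lactone closes as a five-membered ring by O1–C5 bond formation at the radical centre (if hydroxyl rebound competes, the γ-hydroxy acid closes to the same lactone by 5-exo-trig acyl substitution). The new stereocentre C5 (R) results from the choice between the two diastereotopic C5 hydrogens followed by rebound with retention; the chiral ligand controls this choice and the C4 ester reinforces it, because the side chain avoids the ester in the cyclic transition state and ends trans to it. Site selectivity is required against thirteen further chain methylenes, the C3 methylene and the C4–H bond: the bound acid reaches C5 through the favoured 1,7-transfer array (the other γ atom is the ester carbon), C3–H and C4–H are α to carbonyl groups and would lead to strained rings, the ketone deactivates the far end of the chain, and the bulky silyl groups of the ligand disfavour undirected attack on the middle of the chain. The ketone is left free on purpose, since a ketal would offer activated C–H bonds and would not survive aqueous peroxide in an acidic alcohol.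

Step 8
Reactants: 11 methyl (2R,3S)-5-oxo-2-(14-oxopentadecyl)oxolane-3-carboxylate
Product: 12 (2R,3S)-5-oxo-2-(14-oxopentadecyl)oxolane-3-carboxylic acid
Conditions: 6 M HCl, 1,4-dioxane, 100 °C
Reagents that add atoms: water, O
Why: Acid-catalysed ester hydrolysis; the γ-lactone stays closed in acid, no base is present that could open the ring by β-elimination, and since trans is the thermodynamically preferred arrangement the C4 centre is not endangered.

Step 9
Reactants: 12 (2R,3S)-5-oxo-2-(14-oxopentadecyl)oxolane-3-carboxylic acid
Product: 13 (2R,3S)-2-[13-(2-methyl-1,3-dioxolan-2-yl)tridecyl]-5-oxooxolane-3-carboxylic acid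
Conditions: 2-ethyl-2-methyl-1,3-dioxolane (as solvent), TsOH·H2O (5 mol%), 40 °C, butanone distilled off; Et3N quench
Reagents that add atoms: 2-ethyl-2-methyl-1,3-dioxolane, CCC1(C)OCCO1
Why: Acid-catalysed transketalization (exchange dioxolanation) masks the methyl ketone, which would otherwise be carboxylated in step 10; with no free alcohol present the carboxylic acid should not be esterified, the lactone is inert, and removal of butanone drives the equilibrium.

Step 10
Reactants: 13 (2R,3S)-2-[13-(2-methyl-1,3-dioxolan-2-yl)tridecyl]-5-oxooxolane-3-carboxylic acid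
Product: 15 (2R,3S)-4-methylidene-2-[13-(2-methyl-1,3-dioxolan-2-yl)tridecyl]-5-oxooxolane-3-carboxylic acid, via C3-carboxylated diacid 14 (not isolated)
Conditions: MeOMgOCO2Me (2 M in DMF, 35 equiv), 130 °C; cold 1 M HCl; then 37% aq. HCHO, PhNHMe, NaOAc, AcOH, rt
Reagents that add atoms: formaldehyde, C=O (the carboxyl carbon that MeOMgOCO2Me, CO[Mg]OC(=O)OC, places on 14 is lost again as CO2)
Why: Stiles carboxylation (chelation-driven carboxylation of the lactone enolate at C3) followed by decarboxylative Mannich methylenation with formaldehyde and N-methylaniline is the standard way to turn paraconic acids into their α-methylene derivatives; C4 and C5 are not touched, and any ketal lost in the acidic work-up only anticipates step 11.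

Step 11
Reactants: 15 (2R,3S)-4-methylidene-2-[13-(2-methyl-1,3-dioxolan-2-yl)tridecyl]-5-oxooxolane-3-carboxylic acid
Product: 16 (2R,3S)-4-methylidene-5-oxo-2-(14-oxopentadecyl)oxolane-3-carboxylic acid
Conditions: 1 M HCl, THF, rt
Reagents that add atoms: water, O
Why: Acid-catalysed ketal hydrolysis frees the methyl ketone; dilute acid at room temperature should neither move the exocyclic double bond into the ring nor epimerize C4 or C5.

**Compound list**

1 | cyclopentadecanolide (oxacyclohexadecan-2-one) | O=C1CCCCCCCCCCCCCCO1 | starting material
2 | 15-hydroxy-N-methoxy-N-methylpentadecanamide | CON(C)C(=O)CCCCCCCCCCCCCCO | intermediate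
3 | 16-hydroxyhexadecan-2-one | CC(=O)CCCCCCCCCCCCCCO | intermediate
4 | 15-oxohexadecanal | CC(=O)CCCCCCCCCCCCCC=O | intermediate
5 | triphenylphosphine | c1ccc(cc1)P(c1ccccc1)c1ccccc1 | starting material
6 | maleic anhydride | O=C1OC(=O)C=C1 | starting material
7 | 3-(triphenyl-λ5-phosphanylidene)oxolane-2,5-dione (ylide anhydride) | O=C1CC(=P(c2ccccc2)(c2ccccc2)c2ccccc2)C(=O)O1 | intermediate
8 | 3-(methoxycarbonyl)-3-(triphenyl-λ5-phosphanylidene)propanoic acid | COC(=O)C(CC(=O)O)=P(c1ccccc1)(c1ccccc1)c1ccccc1 | intermediate
9 | (3E)-3-(methoxycarbonyl)-18-oxononadec-3-enoic acid | OC(=O)C/C(C(=O)OC)=C\CCCCCCCCCCCCCC(C)=O | intermediate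
10 | (3R)-3-(methoxycarbonyl)-18-oxononadecanoic acid | OC(=O)C[C@H](C(=O)OC)CCCCCCCCCCCCCCC(C)=O | intermediate
11 | methyl (2R,3S)-5-oxo-2-(14-oxopentadecyl)oxolane-3-carboxylate | O=C1O[C@H](CCCCCCCCCCCCCC(C)=O)[C@@H](C(=O)OC)C1 | intermediate
12 | (2R,3S)-5-oxo-2-(14-oxopentadecyl)oxolane-3-carboxylic acid | O=C1O[C@H](CCCCCCCCCCCCCC(C)=O)[C@@H](C(=O)O)C1 | intermediate
13 | (2R,3S)-2-[13-(2-methyl-1,3-dioxolan-2-yl)tridecyl]-5-oxooxolane-3-carboxylic acid | O=C1O[C@H](CCCCCCCCCCCCCC2(C)OCCO2)[C@@H](C(=O)O)C1 | intermediate
14 | (2R,3S)-2-[13-(2-methyl-1,3-dioxolan-2-yl)tridecyl]-5-oxooxolane-3,4-dicarboxylic acid (configuration at the new carboxyl-bearing carbon not defined; it is lost in the same step) | O=C1O[C@H](CCCCCCCCCCCCCC2(C)OCCO2)[C@@H](C(=O)O)C1C(=O)O | intermediate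
15 | (2R,3S)-4-methylidene-2-[13-(2-methyl-1,3-dioxolan-2-yl)tridecyl]-5-oxooxolane-3-carboxylic acid | C=C1C(=O)O[C@H](CCCCCCCCCCCCCC2(C)OCCO2)[C@H]1C(=O)O | intermediate
16 | (2R,3S)-4-methylidene-5-oxo-2-(14-oxopentadecyl)oxolane-3-carboxylic acid | C=C1C(=O)O[C@H](CCCCCCCCCCCCCC(C)=O)[C@H]1C(=O)O | target

**Count and risks**

Total steps: 11. Longest linear sequence: 10 (steps 1–3 and 5–11 from cyclopentadecanolide); step 4 is a one-step side branch.

Steps most likely to fail:

1. Step 7 (directed C–H lactonization). Hydrogen abstraction at the electron-poor C5 methylene may be too slow, so that peroxide is consumed unproductively or undirected oxidation of mid-chain methylenes takes over; the facial choice at C5 may also be insufficient. Unreacted 10 is an acid, separable from neutral 11 by base extraction, and can be resubmitted. The fallback uses known chemistry, sets out from aldehyde 4 and returns at acid 12, bypassing steps 5–8. (4S)-4-Benzyl-1,3-oxazolidin-2-one is N-acylated (n-BuLi, THF, −78 °C) with methyl 4-chloro-4-oxobutanoate to give (4S)-4-benzyl-3-(4-methoxy-4-oxobutanoyl)-1,3-oxazolidin-2-one F1. Its boron Z-enolate (Bu2BOTf kept just below one equivalent relative to the imide, iPr2NEt, CH2Cl2, −78 °C, so that the methyl ketone of 4 is not enolized) should add to 4 in an Evans syn-aldol reaction to give methyl (3S,4R)-3-{[(4S)-4-benzyl-2-oxo-1,3-oxazolidin-3-yl]carbonyl}-4-hydroxy-18-oxononadecanoate F2. A syn aldol of this kind closes, spontaneously or with catalytic TsOH, to the trans lactone (4S)-4-benzyl-3-{[(2R,3S)-5-oxo-2-(14-oxopentadecyl)oxolan-3-yl]carbonyl}-1,3-oxazolidin-2-one F3. LiOH/H2O2 (THF–H2O, 0 °C), followed by acidification to re-close any opened lactone, then removes the auxiliary and gives 12.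

2. Step 10 (carboxylation/methylenation). Incomplete C3 carboxylation, or lactone opening and decarboxylation during the long heating in DMF, would lower the throughput. The fallback sets out from 13 and returns at 15. The dianion of 13 (LiN(SiMe3)2, 2.3 equiv, THF, −78 °C) is aminomethylated at C3 with dimethylmethyleneiminium iodide (Eschenmoser's salt) to give (2R,3S)-4-[(dimethylamino)methyl]-2-[13-(2-methyl-1,3-dioxolan-2-yl)tridecyl]-5-oxooxolane-3-carboxylic acid F4. N-Methylation with MeI in MeOH gives {[(4S,5R)-4-carboxy-5-[13-(2-methyl-1,3-dioxolan-2-yl)tridecyl]-2-oxooxolan-3-yl]methyl}trimethylammonium iodide F5, which should undergo E1cB elimination on treatment with aqueous NaHCO3 to give 15.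

3. Step 9 (ketalization beside a free acid). The exchange may stall short of completion, the acid may be partly esterified by ring-opened reagent, or the ketal may re-open during isolation under catalysis by the molecule's own carboxyl group. The fallback sets out from 11 and returns at 13. The ketone of 11 is ketalized first under standard conditions (ethylene glycol, TsOH, benzene, reflux with water separator) to methyl (2R,3S)-2-[13-(2-methyl-1,3-dioxolan-2-yl)tridecyl]-5-oxooxolane-3-carboxylate F6. The methyl ester is then cleaved under neutral conditions with Me3SnOH (ClCH2CH2Cl, 80 °C; brief KHSO4 wash), which should give 13 without exposing the ketal to strong acid.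

**Further compounds**

F1 | step 7 | (4S)-4-benzyl-3-(4-methoxy-4-oxobutanoyl)-1,3-oxazolidin-2-one | COC(=O)CCC(=O)N1[C@@H](Cc2ccccc2)COC1=O
F2 | step 7 | methyl (3S,4R)-3-{[(4S)-4-benzyl-2-oxo-1,3-oxazolidin-3-yl]carbonyl}-4-hydroxy-18-oxononadecanoate | O[C@H](CCCCCCCCCCCCCC(C)=O)[C@@H](C(=O)N1[C@@H](Cc2ccccc2)COC1=O)CC(=O)OC
F3 | step 7 | (4S)-4-benzyl-3-{[(2R,3S)-5-oxo-2-(14-oxopentadecyl)oxolan-3-yl]carbonyl}-1,3-oxazolidin-2-one | O=C1O[C@H](CCCCCCCCCCCCCC(C)=O)[C@@H](C(=O)N2[C@@H](Cc3ccccc3)COC2=O)C1
F4 | step 10 | (2R,3S)-4-[(dimethylamino)methyl]-2-[13-(2-methyl-1,3-dioxolan-2-yl)tridecyl]-5-oxooxolane-3-carboxylic acid (configuration at the aminomethyl-bearing carbon not defined) | CN(C)CC1C(=O)O[C@H](CCCCCCCCCCCCCC2(C)OCCO2)[C@H]1C(=O)O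
F5 | step 10 | {[(4S,5R)-4-carboxy-5-[13-(2-methyl-1,3-dioxolan-2-yl)tridecyl]-2-oxooxolan-3-yl]methyl}trimethylammonium iodide | C[N+](C)(C)CC1C(=O)O[C@H](CCCCCCCCCCCCCC2(C)OCCO2)[C@H]1C(=O)O.[I-]
F6 | step 9 | methyl (2R,3S)-2-[13-(2-methyl-1,3-dioxolan-2-yl)tridecyl]-5-oxooxolane-3-carboxylate | O=C1O[C@H](CCCCCCCCCCCCCC2(C)OCCO2)[C@@H](C(=O)OC)C1
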